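## Retrosynthetic overview
1. Structural feature: in the ten-membered ring C1–C10, C5 and C10 face each other across the ring. A C5–C10 bond turns the ring into a trans-decalin (ring A: C1–C5 and C10; ring B: C5–C10). In it C5–OH, C10 and an equatorial C1–OMs form a 1,3-diol monosulfonate, so cutting that bond gives the (E)-C1=C10 alkene and a C5 carbonyl.
2. Target ⇒ exchange of the groups on O6 and O8 ⇒ trans C4–C5 epoxide, made by displacing a C5 mesylate with the C4 hydroxyl ⇒ chelation-controlled reduction of the C4-hydroxy C5-ketone ⇒ Wharton fragmentation.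
3. Decalin ⇒ α-face osmylation of a C4=C5 alkene ⇒ 6α-allylic alcohol from the C5–C6 epoxide of an s-cis C4(15),C5-diene ⇒ 6-exo Heck closure of ring A onto a C5 enol triflate.
4. Ring B ⇒ (+)-3-carene. Its cyclopropane is the masked C7 isopropyl group. It shields the β face for the C8 reduction and for the C10 aldol with 4-pentenal (C1–C4, C15), and Li/NH3 cleavage releases the C5–C6 enolate.
5. Order of rings: ring B (chiral pool), ring A (step 8), ten-membered ring (step 17), epoxide (step 19).

Key step: step 17

Remark: germacrane numbering (C1–C15) is used for every intermediate. β is the face of the C10 methyl group in the decalins, which is the face of the CMe2 bridge in the carane intermediates; α is the opposite face. Commercial (+)-3-carene is taken as the pure (1S,6R) enantiomer.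

## Route

Step 1
Reactants: 1 (+)-3-carene
Product: 2 car-3-en-5-one (C8 ketone conjugated with C9=C10)
Conditions: CrO3, 3,5-dimethylpyrazole, CH2Cl2, −20 °C
Reagents that add atoms: chromium trioxide, O=[Cr](=O)=O
Why: Chromium-mediated allylic oxidation takes the ring CH2 next to the CH end of the trisubstituted alkene (C8), the usual site for 3-carene, and does not touch the two cyclopropane stereocentres.

Step 2
Reactants: 2 car-3-en-5-one
Product: 3 8β-allylic alcohol
Conditions: NaBH4, CeCl3·7H2O, MeOH, −78 to 0 °C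
Reagents that add atoms: none
Why: In this Luche 1,2-reduction hydride arrives on the α face, away from the endo methyl group of the CMe2 bridge, so the hydroxyl ends up β (cis to the cyclopropane), which is the C8 configuration of the target.

Step 3
Reactants: 3 8β-allylic alcohol
Product: 4 8β-TBS ether
Conditions: t-BuMe2SiOTf, 2,6-lutidine, CH2Cl2, 0 °C
Reagents that add atoms: tert-butyldimethylsilyl triflate, CC(C)(C)[Si](C)(C)OS(=O)(=O)C(F)(F)F
Why: Silyl triflate silylation protects the hindered secondary alcohol with a group that lasts until the final step.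

Step 4
Reactants: 4 8β-TBS ether
Product: 6 C5 enone, via 5α-allylic alcohol 5 (not isolated)
Conditions: SeO2 (cat.), t-BuOOH, CH2Cl2, rt; crude material, then Dess–Martin periodinane, CH2Cl2, 0 °C
Reagents that add atoms: tert-butyl hydroperoxide, CC(C)(C)OO
Why: Selenium dioxide allylic oxidation (ene reaction, then [2,3]-shift) hydroxylates the ring CH2 on the more substituted alkene carbon (C5), and Dess–Martin oxidation removes the new carbinol centre to give the C5 enone.

Step 5
Reactants: 6 C5 enone; 7 4-pentenal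
Product: 9 aldol adduct, via lithium enolate 8 (not isolated)
Conditions: LiBH(s-Bu)3, THF, −78 °C; then 7, −78 °C; pH 7 buffer
Reagents that add atoms: none
Why: In this reductive aldol, conjugate hydride addition gives only the C5–C10 enolate, which adds to 7 on the α face because the CMe2 bridge and the 8β-silyloxy group cover the β face, so C10 carries CH3 β and C1 α; a Zimmerman–Traxler transition state predicts the 1α-alcohol drawn, and either C1 epimer is usable because C1 is reset in steps 10 and 11.

Step 6
Reactants: 9 aldol adduct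
Product: 10 C1 triethylsilyl ether
Conditions: Et3SiOTf, 2,6-lutidine, CH2Cl2, −78 °C
Reagents that add atoms: triethylsilyl triflate, CC[Si](CC)(CC)OS(=O)(=O)C(F)(F)F
Why: Silylation at low temperature under non-basic conditions blocks retro-aldol cleavage and installs a group more labile than the C8 TBS ether.

Step 7
Reactants: 10 C1 triethylsilyl ether
Product: 12 C5 enol triflate, via lithium enolate 11 (not isolated)
Conditions: Li, NH3(l)–THF, t-BuOH (1 equiv), −78 °C; NH3 evaporated; PhNTf2, THF, 0 °C
Reagents that add atoms: N-phenylbis(trifluoromethanesulfonimide), O=S(=O)(N(c1ccccc1)S(=O)(=O)C(F)(F)F)C(F)(F)F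
Why: Dissolving-metal cleavage of the conjugated cyclopropyl ketone breaks the exocyclic C6–C11 bond, which is the one aligned with the carbonyl π system; this unmasks the β isopropyl group with C7 unchanged and gives only the C5–C6 enolate, which is trapped as its triflate.

Step 8
Reactants: 12 C5 enol triflate
Product: 13 bicyclic C4(15),C5-diene (1α-OTES)
Conditions: Pd(OAc)2 (10 mol %), PPh3, K2CO3, MeCN, 70 °C
Reagents that add atoms: none
Why: In this 6-exo-trig intramolecular Heck reaction the C5 vinylpalladium adds to C4 of the terminal alkene, and β-hydride elimination of H4 leaves the exocyclic C4=C15 bond, which closes ring A.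

Step 9
Reactants: 13 bicyclic diene
Product: 14 1α-alcohol
Conditions: HF·pyridine, pyridine, THF, 0 °C
Reagents that add atoms: none
Why: Buffered fluoride desilylation removes the triethylsilyl ether faster than the bulkier TBS ether next to the isopropyl group.

Step 10
Reactants: 14 1α-alcohol
Product: 15 C1 ketone
Conditions: Dess–Martin periodinane, CH2Cl2, rt
Reagents that add atoms: none
Why: Dess–Martin oxidation under neutral conditions erases the C1 centre, and the β,γ-unsaturated ketone cannot move into conjugation because C10 is quaternary.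

Step 11
Reactants: 15 C1 ketone
Product: 16 1β-alcohol
Conditions: NaBH4, MeOH, 0 °C
Reagents that add atoms: none
Why: In this borohydride reduction hydride attacks axially from the α face, anti to the angular methyl group, as is general for 10-methyl-1-decalones with an sp2 C5, and gives the equatorial 1β-alcohol.

Step 12
Reactants: 16 1β-alcohol
Product: 17 1β-mesylate diene
Conditions: MsCl, Et3N, CH2Cl2, 0 °C
Reagents that add atoms: methanesulfonyl chloride, CS(=O)(=O)Cl
Why: Sulfonylation of the only free hydroxyl gives an equatorial neopentyl mesylate that has no antiperiplanar hydrogen and no open backside, so it should survive steps 13 to 16.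

Step 13
Reactants: 17 1β-mesylate diene
Product: 18 5α,6α-vinyl epoxide
Conditions: dimethyldioxirane, acetone–CH2Cl2, −40 to −20 °C
Reagents that add atoms: dimethyldioxirane, CC1(C)OO1
Why: Neutral dioxirane epoxidation takes the more substituted, more electron-rich C5=C6 bond of the diene from the α face, because the C10 methyl group and the axial 8β-silyloxy group block the β face; this sets C6.

Step 14
Reactants: 18 5α,6α-vinyl epoxide
Product: 19 6α-allylic alcohol with C4=C5
Conditions: SmI2, THF–MeOH, −78 °C
Reagents that add atoms: none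
Why: In this SmI2 reduction of a vinyl oxirane the allylic C5–O bond breaks and the allylsamarium is protonated at the unhindered C15 terminus, which gives the C4 methyl group and the tetrasubstituted C4=C5 alkene and leaves the C6–O bond α.

Step 15
Reactants: 19 6α-allylic alcohol
Product: 20 6α-PMB ether
Conditions: NaH, 4-methoxybenzyl bromide, Bu4NI (cat.), THF–DMF, 0 °C to rt
Reagents that add atoms: 4-methoxybenzyl bromide, COc1ccc(CBr)cc1
Why: Williamson etherification under basic conditions avoids ionising the allylic alcohol and installs a chelating group that can later be removed oxidatively.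

Step 16
Reactants: 20 6α-PMB ether
Product: 22 fragmentation precursor (4α,5α-diol), via cyclic osmate ester 21 (not isolated)
Conditions: OsO4 (1.1 equiv), pyridine, rt; then aq NaHSO3, THF
Reagents that add atoms: osmium tetroxide, O=[Os](=O)(=O)=O
Why: Stoichiometric syn-dihydroxylation occurs on the α face, anti to the angular methyl group, and sets C4 (OH α, CH3 β, the target configuration) and C5 (OH α, trans ring fusion) in one operation.

Step 17
Reactants: 22 fragmentation precursor
Product: 24 ten-membered (E)-1(10)-ene C4-hydroxy C5-ketone, via potassium C5-alkoxide 23 (not isolated)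
Conditions: KOt-Bu, t-BuOH–THF, 0 °C to rt, short reaction time; pH 7 buffer
Reagents that add atoms: none
Why: KOt-Bu deprotonates the tertiary C5 hydroxyl, and in alkoxide 23 the oxygen lone pair, the C5–C10 bond and the equatorial C1–OMs bond are antiperiplanar in the chair–chair trans-decalin, so C5=O forms, C5–C10 breaks, the C1=C10 π bond forms and mesylate leaves in one concerted event (the Wharton variant of the Grob fragmentation of a cyclic 1,3-diol monosulfonate, the standard way from decalins to (E)-cyclodec-5-enones). The ten-membered ring is not closed end to end but arises by scission of the bond shared by rings A and B, and loss of the two syn-diaxial contacts of the C10 methyl group (with the C4 methyl and the 8β-silyloxy group) adds driving force. No stereocentre is created; the alkene geometry is fixed by the substrate, because C2 and C9 are anti about C1–C10 in the trans-decalin and so end up trans, which is the E isomer. Site selectivity is built in, since the C4 alkoxide has no leaving group in a 1,3-relationship and only waits in equilibrium while the C5 alkoxide fragments. C4, C6, C7 and C8 are spectators, and C6 epimerisation or an α-ketol shift of 24 is held back by low temperature, short contact with base and the negative charge on O4 next to the new ketone.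

Step 18
Reactants: 24 ten-membered hydroxy ketone
Product: 25 (5S)-C4,C5-diol
Conditions: Zn(BH4)2, Et2O, −30 °C
Reagents that add atoms: none
Why: In this Cram-chelate reduction zinc ties the C5 carbonyl to O4 (chelation to the O6 ether predicts the same face), and hydride enters from the outer face on the side of the C4 methyl group and H6, which gives the C5 alcohol needed for a trans epoxide after inversion.

Step 19
Reactants: 25 (5S)-C4,C5-diol
Product: 27 trans C4–C5 epoxide (6-OPMB, 8-OTBS), via C5 mesylate 26 (not isolated)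
Conditions: MsCl, Et3N, CH2Cl2, −10 °C; then K2CO3, MeOH, rt
Reagents that add atoms: none
Why: The secondary C5 hydroxyl is mesylated in preference to the tertiary C4 hydroxyl, and intramolecular SN2 displacement by O4 closes the epoxide with inversion at C5 and retention at C4.

Step 20
Reactants: 27 trans C4–C5 epoxide
Product: 28 C6 alcohol
Conditions: DDQ, CH2Cl2–pH 7 buffer, 0 °C
Reagents that add atoms: none
Why: Oxidative PMB cleavage at neutral pH frees O6 without the acid that would start transannular cyclisation of the epoxy alkene.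

Step 21
Reactants: 28 C6 alcohol; 29 3,4,5-trimethoxybenzoyl chloride
Product: 30 C6 trimethoxybenzoate 8-TBS ether
Conditions: Et3N, DMAP, CH2Cl2, rt
Reagents that add atoms: none
Why: DMAP-catalysed acylation esterifies the only free hydroxyl with retention at C6.

Step 22
Reactants: 30 C6 trimethoxybenzoate 8-TBS ether
Product: 31 target
Conditions: Bu4NF, AcOH, THF, rt
Reagents that add atoms: none
Why: Acetic-acid-buffered fluoride desilylation frees O8 without producing a basic alkoxide that could take the acyl group from O6, and it spares the epoxide.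

## Compound list
1 | (+)-3-carene, (1S,6R)-3,7,7-trimethylbicyclo[4.1.0]hept-3-ene (C10 methyl alkene, C6–C7–C11 cyclopropane β) | CC1=CC[C@@H]2[C@H](C1)C2(C)C | starting material
2 | car-3-en-5-one (C8 ketone, C9=C10, cyclopropane β) | CC1=CC(=O)[C@@H]2[C@H](C1)C2(C)C | intermediate
3 | 8β-allylic alcohol (OH cis to the cyclopropane) | CC1=C[C@@H](O)[C@@H]2[C@H](C1)C2(C)C | intermediate
4 | 8β-TBS ether of 3 | CC1=C[C@@H](O[Si](C)(C)C(C)(C)C)[C@@H]2[C@H](C1)C2(C)C | intermediate
5 | 5α-allylic alcohol, 8β-OTBS | CC1=C[C@@H](O[Si](C)(C)C(C)(C)C)[C@@H]2[C@H]([C@@H]1O)C2(C)C | intermediate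
6 | C5 enone (C5=O, C9=C10, 8β-OTBS, cyclopropane β) | CC1=C[C@@H](O[Si](C)(C)C(C)(C)C)[C@@H]2[C@H](C1=O)C2(C)C | intermediate
7 | 4-pentenal | C=CCCC=O | starting material
8 | lithium C5–C10 enolate of the carane ketone | CC1=C([O-])[C@H]2[C@@H]([C@@H](C1)O[Si](C)(C)C(C)(C)C)C2(C)C.[Li+] | intermediate
9 | aldol adduct (C10: CH3 β, C1 α; C1 carbinol of the 1α series; C5 ketone) | C=CCC[C@H](O)[C@]1(C)C[C@@H](O[Si](C)(C)C(C)(C)C)[C@@H]2[C@H](C1=O)C2(C)C | intermediate
10 | C1 triethylsilyl ether of 9 | C=CCC[C@H](O[Si](CC)(CC)CC)[C@]1(C)C[C@@H](O[Si](C)(C)C(C)(C)C)[C@@H]2[C@H](C1=O)C2(C)C | intermediate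
11 | lithium C5–C6 enolate, 7β-isopropyl | C=CCC[C@H](O[Si](CC)(CC)CC)[C@]1(C)C[C@@H](O[Si](C)(C)C(C)(C)C)[C@@H](C(C)C)C=C1[O-].[Li+] | intermediate
12 | C5 enol triflate (C5=C6), 7β-isopropyl, 8β-OTBS | C=CCC[C@H](O[Si](CC)(CC)CC)[C@]1(C)C[C@@H](O[Si](C)(C)C(C)(C)C)[C@@H](C(C)C)C=C1OS(=O)(=O)C(F)(F)F | intermediate
13 | bicyclic diene (C4=C15, C5=C6), 1α-OTES, 8β-OTBS, 10β-CH3 | C=C1CC[C@H](O[Si](CC)(CC)CC)[C@]2(C)C[C@@H](O[Si](C)(C)C(C)(C)C)[C@@H](C(C)C)C=C12 | intermediate
14 | 1α-alcohol of the diene | C=C1CC[C@H](O)[C@]2(C)C[C@@H](O[Si](C)(C)C(C)(C)C)[C@@H](C(C)C)C=C12 | intermediate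
15 | C1 ketone of the diene | C=C1CCC(=O)[C@]2(C)C[C@@H](O[Si](C)(C)C(C)(C)C)[C@@H](C(C)C)C=C12 | intermediate
16 | 1β-alcohol (equatorial) of the diene | C=C1CC[C@@H](O)[C@]2(C)C[C@@H](O[Si](C)(C)C(C)(C)C)[C@@H](C(C)C)C=C12 | intermediate
17 | 1β-mesylate of the diene | C=C1CC[C@@H](OS(C)(=O)=O)[C@]2(C)C[C@@H](O[Si](C)(C)C(C)(C)C)[C@@H](C(C)C)C=C12 | intermediate
18 | 5α,6α-epoxide next to C4=C15, 1β-OMs | C=C1CC[C@@H](OS(C)(=O)=O)[C@]2(C)C[C@@H](O[Si](C)(C)C(C)(C)C)[C@@H](C(C)C)[C@@H]3O[C@]123 | intermediate
19 | 6α-allylic alcohol, C4=C5, C4 methyl, 1β-OMs | CC1=C2[C@@H](O)[C@H](C(C)C)[C@H](O[Si](C)(C)C(C)(C)C)C[C@@]2(C)[C@H](OS(C)(=O)=O)CC1 | intermediate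
20 | 6α-PMB ether of 19 | CC1=C2[C@@H](OCc3ccc(OC)cc3)[C@H](C(C)C)[C@H](O[Si](C)(C)C(C)(C)C)C[C@@]2(C)[C@H](OS(C)(=O)=O)CC1 | intermediate
21 | cyclic 4α,5α-osmate ester (pyridine ligands not drawn) | CS(=O)(=O)O[C@@H]1CC[C@@]2(C)O[Os](=O)(=O)O[C@]23[C@@H](OCc4ccc(OC)cc4)[C@H](C(C)C)[C@H](O[Si](C)(C)C(C)(C)C)C[C@@]13C | intermediate
22 | trans-decalin precursor: 1β-OMs (eq), 4α-OH/4β-CH3, 5α-OH, 6α-OPMB, 7β-isopropyl, 8β-OTBS, 10β-CH3 | CS(=O)(=O)O[C@@H]1CC[C@@](C)(O)[C@]2(O)[C@@H](OCc3ccc(OC)cc3)[C@H](C(C)C)[C@H](O[Si](C)(C)C(C)(C)C)C[C@@]12C | intermediate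
23 | potassium C5-alkoxide of 22 | CS(=O)(=O)O[C@@H]1CC[C@@](C)(O)[C@]2([O-])[C@@H](OCc3ccc(OC)cc3)[C@H](C(C)C)[C@H](O[Si](C)(C)C(C)(C)C)C[C@@]12C.[K+] | intermediate
24 | ten-membered (E)-1(10)-ene, C5 ketone, C4 tertiary alcohol, 6-OPMB, 8-OTBS | COc1ccc(CO[C@H]2[C@H](C(C)C)[C@H](O[Si](C)(C)C(C)(C)C)C/C(C)=C/CC[C@@](C)(O)C2=O)cc1 | intermediate
25 | (5S)-C4,C5-diol | COc1ccc(CO[C@H]2[C@H](C(C)C)[C@H](O[Si](C)(C)C(C)(C)C)C/C(C)=C/CC[C@@](C)(O)[C@H]2O)cc1 | intermediate
26 | C5 mesylate of 25 | COc1ccc(CO[C@H]2[C@H](C(C)C)[C@H](O[Si](C)(C)C(C)(C)C)C/C(C)=C/CC[C@@](C)(O)[C@H]2OS(C)(=O)=O)cc1 | intermediate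
27 | (4R,5R)-epoxide, 6-OPMB, 8-OTBS | COc1ccc(CO[C@H]2[C@H](C(C)C)[C@H](O[Si](C)(C)C(C)(C)C)C/C(C)=C/CC[C@@]3(C)O[C@H]23)cc1 | intermediate
28 | C6 alcohol, 8-OTBS epoxide | O[C@H]1[C@H](C(C)C)[C@H](O[Si](C)(C)C(C)(C)C)C/C(C)=C/CC[C@@]2(C)O[C@H]12 | intermediate
29 | 3,4,5-trimethoxybenzoyl chloride | COc1cc(C(Cl)=O)cc(OC)c1OC | starting material
30 | C6 3,4,5-trimethoxybenzoate, 8-OTBS | COc1cc(C(=O)O[C@H]2[C@H](C(C)C)[C@H](O[Si](C)(C)C(C)(C)C)C/C(C)=C/CC[C@@]3(C)O[C@H]23)cc(OC)c1OC | intermediate
31 | (1(10)E,4R,5R,6S,7R,8R)-4,5-epoxy-8-hydroxygermacr-1(10)-en-6-yl 3,4,5-trimethoxybenzoate | COc1cc(C(=O)O[C@H]2[C@H](C(C)C)[C@H](O)C/C(C)=C/CC[C@@]3(C)O[C@H]23)cc(OC)c1OC | target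

## Step count and risks
Total step count: 22. Longest linear sequence: 22 steps from (+)-3-carene (7 and 29 are bought).

**Step 17.** With O4 free, prolonged contact with base could cause an α-ketol shift of the product, loss of configuration at C6 by enolisation, or ether formation by an alkoxide in competition with fragmentation.
- The fallback sets out from 22. The equatorial 4α-hydroxyl is silylated selectively (Et3SiOTf, 2,6-lutidine, −78 °C) to give the C4 triethylsilyl ether of the precursor F1.
- KOt-Bu fragmentation of F1 gives the C4 silyloxy ketone F2, which has no α-hydroxyl and cannot undergo the ketol shift. Any silyl migration from O4 to O5 only delays the reaction, because only the C5 alkoxide can fragment.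
- HF·pyridine removes the triethylsilyl group, and the route is rejoined at 24.

**Step 16.** Osmylation of the tetrasubstituted alkene, which sits between a quaternary carbon and a benzyloxy carbon, may be very slow or stop at partial conversion.
- The fallback sets out from 19, before the PMB group is introduced, and uses hydrogen-bond delivery. OsO4 and TMEDA in CH2Cl2 at −78 °C are steered by the free 6α-hydroxyl to the same α face and give the chelated osmate ester F3.
- Aqueous Na2SO3 cleaves F3 to the 4α,5α,6α-triol mesylate F4.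
- Acid-catalysed benzyl transfer from 4-methoxybenzyl trichloroacetimidate (La(OTf)3 cat., toluene) reaches only the secondary O6, and the route is rejoined at 22.

**Step 13.** The two alkenes of the diene may be discriminated poorly, or the tertiary allylic epoxide may open before it can be reduced.
- The fallback sets out from 17 and replaces steps 13 and 14 by a 1,4-hydrosilylation. HSiCl3 with [PdCl(C3H5)]2 and PPh3 delivers hydrogen to C15 and silicon to the less substituted allyl terminus C6 on the open α face, giving the 6α-trichlorosilane F5.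
- EtOH and Et3N convert F5 into the 6α-triethoxysilane F6.
- Tamao oxidation (H2O2, KF, KHCO3, THF–MeOH) replaces silicon by hydroxyl with retention, and the route is rejoined at 19.

## Further compounds
F1 | step 17 | C4 triethylsilyl ether of precursor 22 | CS(=O)(=O)O[C@@H]1CC[C@@](C)(O[Si](CC)(CC)CC)[C@]2(O)[C@@H](OCc3ccc(OC)cc3)[C@H](C(C)C)[C@H](O[Si](C)(C)C(C)(C)C)C[C@@]12C
F2 | step 17 | C4 triethylsilyl ether of ketone 24 | COc1ccc(CO[C@H]2[C@H](C(C)C)[C@H](O[Si](C)(C)C(C)(C)C)C/C(C)=C/CC[C@@](C)(O[Si](CC)(CC)CC)C2=O)cc1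
F3 | step 16 | cyclic 4α,5α-osmate ester of 19 (TMEDA ligand not drawn) | CS(=O)(=O)O[C@@H]1CC[C@@]2(C)O[Os](=O)(=O)O[C@]23[C@@H](O)[C@H](C(C)C)[C@H](O[Si](C)(C)C(C)(C)C)C[C@@]13C
F4 | step 16 | 4α,5α,6α-triol 1β-mesylate | CS(=O)(=O)O[C@@H]1CC[C@@](C)(O)[C@]2(O)[C@@H](O)[C@H](C(C)C)[C@H](O[Si](C)(C)C(C)(C)C)C[C@@]12C
F5 | step 13 | 6α-trichlorosilyl C4=C5 alkene 1β-mesylate | CC1=C2[C@@H]([Si](Cl)(Cl)Cl)[C@H](C(C)C)[C@H](O[Si](C)(C)C(C)(C)C)C[C@@]2(C)[C@H](OS(C)(=O)=O)CC1
F6 | step 13 | 6α-triethoxysilyl C4=C5 alkene 1β-mesylate | CC1=C2[C@@H]([Si](OCC)(OCC)OCC)[C@H](C(C)C)[C@H](O[Si](C)(C)C(C)(C)C)C[C@@]2(C)[C@H](OS(C)(=O)=O)CC1
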